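All runs were computed with constants of no real substance, noise included.

**Gas clock.** Follow the gas taken up, not the clock. Substrate takes one gas to give target. We read what is missing from the percentages as over-reacted product, made from target with a second gas.

in all of them: gas phase 1.7 mM (held)
- green: substrate 0.0070 M; run made earlier
- blue: substrate 0.011 M; run made earlier
- flask: substrate 0.0050 M; time 2.0 min

- green (time / s: target / %, substrate / %): 10.0: 19.8, 79.5; 15.0: 28.7, 69.8; 25.0: 44.5, 49.8; 40.0: 56.9, 26.7; 60.0: 52.5, 7.7; 90.0: 16.9, 0.6
- blue (time / s: target / %, substrate / %): 10.0: 12.4, 85.6; 15.0: 19.3, 78.6; 25.0: 31.5, 65.3; 40.0: 46.0, 47.7; 60.0: 56.8, 27.0; 90.0: 52.1, 7.8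

(scatter of a reading: 0.5 percentage points)

- the moment within 2.0 min at which there is most target
- the amount of target, in percent of the substrate charged, at that time
- the first time at which target reaches 29%, in the same percent, in min

- at the start none of the gas phase is in solution

**Two readings.** So gas used is the charge times the substrate consumed plus the over-reacted product. Green, by its reading at 60.0 s, gives 0.154 mM/s, gas used per time, which we call the uptake. Blue gives a little more, 0.164 mM/s. We keep green, whose charge stands 2.00 mM from the flask's, against 6.00 mM for blue. Between green's readings at 25.0 s and 40.0 s we read a selectivity factor of 0.349. Target stops rising where [target]/[substrate] reaches its inverse, 2.87.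

**Our bracket.** Green at 40.0 s stands lower, at 2.13. Its gas demand, scaled to the flask's charge and divided by the uptake, gives a lower bound of 0.485 min, if the uptake holds. Green at 60.0 s stands higher, at 6.82, which gives an upper bound of 0.714 min. Consecutive steps with our factor tighten this to 0.559 min.

**The forecast.** It gives 0.57 min, 58.4% and 0.175 min, inside our bracket, on the ground that “The gas supply therefore limits the rate”.

**The flask.** It gives 0.579 min, 57.5% and 0.189 min, so the forecast stands, and the time lies inside our bracket.

    gas phase ⇌ dissolved gas, rate k1*(csat - [dissolved gas]) (kL = 0.101 /s)
    substrate + dissolved gas → target (k = 471 /M/s)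
    dissolved gas + target → over-reacted product (k = 159 /M/s)
    dissolved gas ⇌ dormant form (K = 1.90, k = 0.563 /s)

**What to watch.** Up to 0.579 min the flask's uptake averages 0.149 mM/s. The peak stands at 57.5% because target takes gas too. The run without that step reaches 100%, so the forecast's 58.4% is wrong for that run. For the neighbour read at 30 s, the uptake gives 92.5% of its charge in gas. It holds 26.9% substrate and 16.8% over-reacted product, which counts 89.9%.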